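## Retrosynthetic overview

1. The one strategic disconnection is the diaryl ether bond between C-7 of the lower (epigallocatechin) unit and O-4' of the upper (gallocatechin) unit, made late by a C–O cross-coupling of an aryl tosylate and a phenol.
2. Lower unit: (-)-epigallocatechin 1 → ring B ketal 2 → [7-O-tosylate 3, in the flask] → dibenzyl tosylate 4 (C-7 electrophile).
3. Upper unit: (+)-gallocatechin 5 → [4'-O-allyl ether 6, in the flask] → allyl tetrabenzyl ether 7 → 4'-phenol 8 (O nucleophile).
4. 4 + 8 → protected dimer 9 → global hydrogenolysis → target 10.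
5. Ring order: no ring is built. All six rings and all four stereocentres are bought with the two catechins and carried through.

Assumption: (-)-epigallocatechin (2R,3R) and (+)-gallocatechin (2R,3S) are bought as single natural enantiomers; the target is read as upper unit 2R,3S and lower unit 2R,3R.

## Route

Step 1
Reactants: 1 (-)-epigallocatechin
Product: 2 3',4'-O-(diphenylmethylene)-(-)-epigallocatechin
Conditions: Ph2CCl2 (1.2 equiv), K2CO3 (3 equiv), MeCN, Ar, rt
Reagents that add atoms: dichlorodiphenylmethane, ClC(Cl)(c1ccccc1)c1ccccc1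
Why: Ketalization by double Williamson-type O-alkylation with a gem-dichloride: only the vicinal ring B hydroxyls can close the five-membered benzodioxole, acyclic adducts of the ring A phenols hydrolyse on work-up, and no stereocentre is touched; tying up O-4' also blocks the quinone-methide opening of ring C that epimerizes C2 under base.

Step 2
Reactants: 2 3',4'-O-(diphenylmethylene)-(-)-epigallocatechin
Product: 4 5,5'-di-O-benzyl-3',4'-O-(diphenylmethylene)-7-O-tosyl-(-)-epigallocatechin, via 7-O-tosylate 3 (not isolated)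
Conditions: TsCl (1.05 equiv), K2CO3, acetone, 0 °C; then BnBr (2.5 equiv), K2CO3, n-Bu4NI (cat.), DMF, rt
Reagents that add atoms: p-toluenesulfonyl chloride, Cc1ccc(cc1)S(Cl)(=O)=O; benzyl bromide, BrCc1ccccc1
Why: Phenol sulfonylation then Williamson etherification in one pot: the 7-OH is the most acidic and the only unflanked phenol of 2 (5-OH sits next to C4a, the ring B OH next to a ketal oxygen), so it takes the single equivalent of TsCl; the two remaining phenols are then benzylated, the secondary 3-OH is inert to K2CO3, the aryl tosylate does not migrate, and no stereocentre is touched.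

Step 3
Reactants: 5 (+)-gallocatechin
Product: 7 4'-O-allyl-5,7,3',5'-tetra-O-benzyl-(+)-gallocatechin, via 4'-O-allylgallocatechin 6 (not isolated)
Conditions: allyl bromide (1.05 equiv), K2CO3 (1.0 equiv), DMF, Ar, 0 °C; then BnBr (4.5 equiv), K2CO3 (5 equiv), DMF, 0 °C to rt
Reagents that add atoms: allyl bromide, C=CCBr; benzyl bromide, BrCc1ccccc1
Why: Two Williamson etherifications in one pot: the central 4'-OH, flanked by two hydroxyls, is the most acidic phenol of gallocatechin, so one equivalent of carbonate and allyl bromide parks an allyl group there; the four remaining phenols are then benzylated, the 3-OH stays free, and capping O-4' first protects C2 from base-induced epimerization.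

Step 4
Reactants: 7 4'-O-allyl-5,7,3',5'-tetra-O-benzyl-(+)-gallocatechin
Product: 8 5,7,3',5'-tetra-O-benzyl-(+)-gallocatechin
Conditions: Pd(PPh3)4 (3 mol%), morpholine (5 equiv), THF, rt
Reagents that add atoms: none
Why: Tsuji–Trost-type deallylation: zerovalent palladium ionizes the aryl allyl ether to a pi-allyl complex that morpholine traps, benzyl ethers are inert, and at room temperature with only an amine base the freed 4'-phenol does not epimerize C2.

Step 5
Reactants: 4 5,5'-di-O-benzyl-3',4'-O-(diphenylmethylene)-7-O-tosyl-(-)-epigallocatechin; 8 5,7,3',5'-tetra-O-benzyl-(+)-gallocatechin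
Product: 9 protected dimer in which O-4' of 5,7,3',5'-tetra-O-benzyl-(+)-gallocatechin is bonded to C-7 of the 5,5'-di-O-benzyl-3',4'-O-(diphenylmethylene)-(-)-epigallocatechin unit
Conditions: Pd2(dba)3 (2.5 mol%), tBuBrettPhos (6 mol%), K3PO4 (2 equiv), toluene, 90 °C
Reagents that add atoms: none
Why: Proposed new method: palladium-catalysed C–O cross-coupling of an aryl tosylate with a hindered phenol, which to my knowledge has not been shown — zerovalent palladium on the bulky, electron-rich di-tert-butyl biaryl phosphine inserts into the unhindered C7–OTs bond of 4 (inductively activated by two meta oxygens), K3PO4 exchanges tosylate on divalent palladium for the 2,6-dibenzyloxyphenoxide of 8, and ligand bulk drives C–O reductive elimination; the closest known reactions are the Buchwald–Hartwig diaryl ether synthesis from aryl halides and triflates and the palladium-catalysed amination and amidation of aryl tosylates and mesylates with the same ligand family; no stereocentre is formed, K3PO4 is too weak to ionize the 3-OH groups, and O-arylation removes the one phenoxide that could open ring C at C2.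

Step 6
Reactants: 9 protected dimer
Product: 10 target
Conditions: H2 (1 atm), Pd(OH)2/C, THF/MeOH 1:1, rt
Reagents that add atoms: none
Why: Hydrogenolysis removes the six benzyl ethers and the diphenylmethylene ketal in one operation, while the diaryl ether, the chroman C2–O bonds and all four stereocentres are untouched under these neutral conditions.

## Compound list

1 | (-)-epigallocatechin, (2R,3R)-2-(3,4,5-trihydroxyphenyl)chromane-3,5,7-triol | Oc1cc(O)c2c(c1)O[C@H](c1cc(O)c(O)c(O)c1)[C@H](O)C2 | starting material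
2 | 3',4'-O-(diphenylmethylene)-(-)-epigallocatechin, (2R,3R)-2-(7-hydroxy-2,2-diphenyl-1,3-benzodioxol-5-yl)chromane-3,5,7-triol | Oc1cc(O)c2c(c1)O[C@H](c1cc(O)c3OC(c4ccccc4)(c4ccccc4)Oc3c1)[C@H](O)C2 | intermediate
3 | 3',4'-O-(diphenylmethylene)-7-O-tosyl-(-)-epigallocatechin (not isolated) | Cc1ccc(cc1)S(=O)(=O)Oc1cc(O)c2c(c1)O[C@H](c1cc(O)c3OC(c4ccccc4)(c4ccccc4)Oc3c1)[C@H](O)C2 | intermediate
4 | 5,5'-di-O-benzyl-3',4'-O-(diphenylmethylene)-7-O-tosyl-(-)-epigallocatechin (2R,3R; free 3-OH) | Cc1ccc(cc1)S(=O)(=O)Oc1cc(OCc5ccccc5)c2c(c1)O[C@H](c1cc(OCc5ccccc5)c3OC(c4ccccc4)(c4ccccc4)Oc3c1)[C@H](O)C2 | intermediate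
5 | (+)-gallocatechin, (2R,3S)-2-(3,4,5-trihydroxyphenyl)chromane-3,5,7-triol | Oc1cc(O)c2c(c1)O[C@H](c1cc(O)c(O)c(O)c1)[C@@H](O)C2 | starting material
6 | 4'-O-allyl-(+)-gallocatechin (not isolated) | Oc1cc(O)c2c(c1)O[C@H](c1cc(O)c(OCC=C)c(O)c1)[C@@H](O)C2 | intermediate
7 | 4'-O-allyl-5,7,3',5'-tetra-O-benzyl-(+)-gallocatechin (2R,3S; free 3-OH) | c1ccccc1COc1cc(OCc3ccccc3)c2c(c1)O[C@H](c1cc(OCc3ccccc3)c(OCC=C)c(OCc3ccccc3)c1)[C@@H](O)C2 | intermediate
8 | 5,7,3',5'-tetra-O-benzyl-(+)-gallocatechin (2R,3S; free 4'-OH and 3-OH) | c1ccccc1COc1cc(OCc3ccccc3)c2c(c1)O[C@H](c1cc(OCc3ccccc3)c(O)c(OCc3ccccc3)c1)[C@@H](O)C2 | intermediate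
9 | protected dimer: O-4' of 5,7,3',5'-tetra-O-benzyl-(+)-gallocatechin bonded to C-7 of 5,5'-di-O-benzyl-3',4'-O-(diphenylmethylene)-(-)-epigallocatechin (upper 2R,3S; lower 2R,3R) | c1ccccc1COc1cc(OCc3ccccc3)c2c(c1)O[C@H](c1cc(OCc3ccccc3)c(Oc4cc(OCc5ccccc5)c6c(c4)O[C@H](c4cc(OCc5ccccc5)c7OC(c5ccccc5)(c5ccccc5)Oc7c4)[C@H](O)C6)c(OCc3ccccc3)c1)[C@@H](O)C2 | intermediate
10 | (2R,3S)-2-[4-{[(2R,3R)-3,5-dihydroxy-2-(3,4,5-trihydroxyphenyl)chroman-7-yl]oxy}-3,5-dihydroxyphenyl]chromane-3,5,7-triol | Oc1cc(O)c2c(c1)O[C@H](c1cc(O)c(Oc3cc(O)c4c(c3)O[C@H](c3cc(O)c(O)c(O)c3)[C@H](O)C4)c(O)c1)[C@@H](O)C2 | target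

## Step count and risks

Total step count: 6 (steps 2 and 3 are each one pot with an intermediate that is not isolated).
Longest linear sequence: 4 steps (steps 1, 2, 5, 6; equally steps 3, 4, 5, 6).

The three steps most likely to fail:

Step 5, the proposed new coupling. Oxidative addition into the tosylate may need a temperature at which the potassium 4'-phenoxide of 8 begins to open ring C and epimerize C2, or the C–O reductive elimination may stall. The fallback uses known chemistry and swaps the electrophile for the pseudohalide class on which palladium-catalysed diaryl ether formation is established. It sets out from 2: PhNTf2 and Et3N in CH2Cl2 at 0 °C give 7-O-triflyl-3',4'-O-(diphenylmethylene)-(-)-epigallocatechin F1; BnBr and K2CO3 in DMF give 5,5'-di-O-benzyl-7-O-triflyl-3',4'-O-(diphenylmethylene)-(-)-epigallocatechin F2; F2 and 8 are then joined under Buchwald-type aryl triflate etherification conditions (Pd2(dba)3, tBuXPhos, K3PO4, toluene, 80 °C). This comes back to the route at 9.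

Step 3, the one-pot 4'-selective allylation of unprotected gallocatechin. The ring A phenols are only about one pKa unit less acidic, so 7-O- and 3'-O-allyl isomers may form and are hard to separate from 7. The fallback takes the ring A phenols out of the competition before the 4'-oxygen is singled out. It sets out from 5: Ph2CCl2 and K2CO3 in MeCN give 3',4'-O-(diphenylmethylene)-(+)-gallocatechin F3; BnBr and K2CO3 give 5,7,5'-tri-O-benzyl-3',4'-O-(diphenylmethylene)-(+)-gallocatechin F4; aqueous acetic acid at 80 °C removes the ketal to give 5,7,5'-tri-O-benzyl-(+)-gallocatechin F5; one equivalent each of K2CO3 and allyl bromide then alkylates the central, more acidic of the two remaining phenols to give 4'-O-allyl-5,7,5'-tri-O-benzyl-(+)-gallocatechin F6; benzylation of the last phenol comes back to the route at 7.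

Step 2, the 7-selective tosylation of triol 2. The acidity margin over the 5-OH and the ring B OH is small, and a ring B tosylate isomer would carry through to a wrong ether in step 5. The fallback replaces direct activation by steric selection with a bulky temporary silyl group and stepwise isolation. It sets out from 2: TIPSCl and imidazole in DMF at 0 °C give 7-O-triisopropylsilyl-3',4'-O-(diphenylmethylene)-(-)-epigallocatechin F7; BnBr and K2CO3 give 5,5'-di-O-benzyl-7-O-triisopropylsilyl-3',4'-O-(diphenylmethylene)-(-)-epigallocatechin F8; Bu4NF in THF at 0 °C frees 5,5'-di-O-benzyl-3',4'-O-(diphenylmethylene)-(-)-epigallocatechin F9; TsCl and K2CO3 in acetone then tosylate its only phenol and come back to the route at 4.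

## Further compounds

F1 | step 5 | 7-O-triflyl-3',4'-O-(diphenylmethylene)-(-)-epigallocatechin | FC(F)(F)S(=O)(=O)Oc1cc(O)c2c(c1)O[C@H](c1cc(O)c3OC(c4ccccc4)(c4ccccc4)Oc3c1)[C@H](O)C2
F2 | step 5 | 5,5'-di-O-benzyl-7-O-triflyl-3',4'-O-(diphenylmethylene)-(-)-epigallocatechin | FC(F)(F)S(=O)(=O)Oc1cc(OCc5ccccc5)c2c(c1)O[C@H](c1cc(OCc5ccccc5)c3OC(c4ccccc4)(c4ccccc4)Oc3c1)[C@H](O)C2
F3 | step 3 | 3',4'-O-(diphenylmethylene)-(+)-gallocatechin | Oc1cc(O)c2c(c1)O[C@H](c1cc(O)c3OC(c4ccccc4)(c4ccccc4)Oc3c1)[C@@H](O)C2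
F4 | step 3 | 5,7,5'-tri-O-benzyl-3',4'-O-(diphenylmethylene)-(+)-gallocatechin | c1ccccc1COc1cc(OCc5ccccc5)c2c(c1)O[C@H](c1cc(OCc5ccccc5)c3OC(c4ccccc4)(c4ccccc4)Oc3c1)[C@@H](O)C2
F5 | step 3 | 5,7,5'-tri-O-benzyl-(+)-gallocatechin (free 3'-OH and 4'-OH) | c1ccccc1COc1cc(OCc5ccccc5)c2c(c1)O[C@H](c1cc(OCc5ccccc5)c(O)c(O)c1)[C@@H](O)C2
F6 | step 3 | 4'-O-allyl-5,7,5'-tri-O-benzyl-(+)-gallocatechin (free 3'-OH) | c1ccccc1COc1cc(OCc5ccccc5)c2c(c1)O[C@H](c1cc(OCc5ccccc5)c(OCC=C)c(O)c1)[C@@H](O)C2
F7 | step 2 | 7-O-triisopropylsilyl-3',4'-O-(diphenylmethylene)-(-)-epigallocatechin | CC(C)[Si](C(C)C)(C(C)C)Oc1cc(O)c2c(c1)O[C@H](c1cc(O)c3OC(c4ccccc4)(c4ccccc4)Oc3c1)[C@H](O)C2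
F8 | step 2 | 5,5'-di-O-benzyl-7-O-triisopropylsilyl-3',4'-O-(diphenylmethylene)-(-)-epigallocatechin | CC(C)[Si](C(C)C)(C(C)C)Oc1cc(OCc5ccccc5)c2c(c1)O[C@H](c1cc(OCc5ccccc5)c3OC(c4ccccc4)(c4ccccc4)Oc3c1)[C@H](O)C2
F9 | step 2 | 5,5'-di-O-benzyl-3',4'-O-(diphenylmethylene)-(-)-epigallocatechin (free 7-OH) | Oc1cc(OCc5ccccc5)c2c(c1)O[C@H](c1cc(OCc5ccccc5)c3OC(c4ccccc4)(c4ccccc4)Oc3c1)[C@H](O)C2
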